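**Retrosynthetic overview**
- Butyrolactone V comes from global hydrogenolysis of a tri-O-benzyl butenolide; the butenolide ring is formed last.
- The butenolide comes from intramolecular aldol condensation of the (benzyloxy)acetate ester of a tertiary α-hydroxy-β-keto methyl ester (closes C3–C4, with C2/C3 supplied by benzyloxyacetyl chloride).
- The quaternary C5 comes from an intermolecular aldol between the lithium enolate of a Seebach dioxolanone (from an (S)-aryllactic acid) and 4-(benzyloxy)benzaldehyde (forms C4–C5), followed by oxidation and methanolysis of the temporary dioxolanone ring.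
- The (S)-aryllactic acid comes from a chromanyl Grignard reagent and methyl (S)-glycidate.
- The chroman ring is formed first: 4-bromophenol propargyl ether, Claisen cyclisation to the chromene, then Jacobsen epoxidation and hydride opening to set the (S)-carbinol.

Assumption: aldol adduct 16 is carried on as both carbinol epimers, and intermediate 21 as a mixture at its two transient centres, because these centres are removed in the following operations.

**Step 1**
Reactants: 1 4-bromophenol; 2 3-chloro-3-methylbut-1-yne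
Product: 3 1-bromo-4-[(2-methylbut-3-yn-2-yl)oxy]benzene
Conditions: DBU, CuCl2·2H2O (0.5 mol %), MeCN, 0 °C → rt
Reagents that add atoms: none
Why: Copper-catalysed propargylic substitution (O-alkylation of the phenol) gives the tertiary aryl propargyl ether cleanly at low temperature.

**Step 2**
Reactants: 3 1-bromo-4-[(2-methylbut-3-yn-2-yl)oxy]benzene
Product: 5 6-bromo-2,2-dimethyl-2H-chromene, via allenylphenol 4 (not isolated)
Conditions: PhNEt2, 190 °C, 3 h
Reagents that add atoms: none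
Why: Aromatic propargyl Claisen rearrangement, then 1,5-hydrogen shift and oxa-6π electrocyclisation, gives the 2,2-dimethylchromene; the para bromine makes both ortho positions equivalent.

**Step 3**
Reactants: 5 6-bromo-2,2-dimethyl-2H-chromene
Product: 6 (3S,4S)-6-bromo-3,4-epoxy-2,2-dimethylchromane
Conditions: (S,S)-(salen)MnCl [salen = N,N'-bis(3,5-di-tert-butylsalicylidene)-1,2-cyclohexanediamine dianion] (3 mol %), 4-phenylpyridine N-oxide (15 mol %), aq NaOCl (pH 11.3), CH2Cl2, 0 °C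
Reagents that add atoms: sodium hypochlorite, [Na+].[O-]Cl
Why: Jacobsen–Katsuki epoxidation, for which 2,2-dimethylchromenes are among the best substrates (typically above 95 % ee); the (S,S) catalyst gives the (3S,4S) epoxide, setting the future chromanol centre.

**Step 4**
Reactants: 6 (3S,4S)-6-bromo-3,4-epoxy-2,2-dimethylchromane
Product: 7 (3S)-6-bromo-2,2-dimethyl-3,4-dihydro-2H-chromen-3-ol
Conditions: LiAlH4, THF, 0 °C → rt; then H2O, aq NaOH
Reagents that add atoms: none
Why: Regioselective SN2 hydride opening at the benzylic C4 (C3 is neopentyl-like and blocked) leaves the C3–O bond untouched, so the (S) configuration is retained; the product can be recrystallised to raise ee.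

**Step 5**
Reactants: 7 (3S)-6-bromo-2,2-dimethyl-3,4-dihydro-2H-chromen-3-ol
Product: 8 (3S)-3-(benzyloxy)-6-bromo-2,2-dimethyl-3,4-dihydro-2H-chromene
Conditions: NaH, BnBr, Bu4NI (cat.), THF/DMF, 0 °C → rt
Reagents that add atoms: benzyl bromide, BrCc1ccccc1
Why: Williamson etherification protects the carbinol as a benzyl ether that survives Grignard, enolate, acid and oxidation chemistry and is removed in the final hydrogenolysis.

**Step 6**
Reactants: 8 (3S)-3-(benzyloxy)-6-bromo-2,2-dimethyl-3,4-dihydro-2H-chromene; 9 methyl (2S)-oxirane-2-carboxylate (methyl (S)-glycidate)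
Product: 11 methyl (2S)-3-[(3S)-3-(benzyloxy)-2,2-dimethyl-3,4-dihydro-2H-chromen-6-yl]-2-hydroxypropanoate, via aryl Grignard reagent 10 (not isolated)
Conditions: Mg, THF, 50 °C; then CuBr·SMe2 (10 mol %), 9, THF, −40 → −20 °C; aq NH4Cl
Reagents that add atoms: none
Why: Copper-catalysed Grignard opening of the epoxide at its unsubstituted terminus is faster than ester addition at low temperature and does not touch the glycidate stereocentre, which becomes the (S)-lactate centre.

**Step 7**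
Reactants: 11 methyl (2S)-3-[(3S)-3-(benzyloxy)-2,2-dimethyl-3,4-dihydro-2H-chromen-6-yl]-2-hydroxypropanoate
Product: 12 (2S)-3-[(3S)-3-(benzyloxy)-2,2-dimethyl-3,4-dihydro-2H-chromen-6-yl]-2-hydroxypropanoic acid
Conditions: LiOH·H2O, THF/H2O (3:1), 0 °C → rt; then 1 M HCl
Reagents that add atoms: lithium hydroxide, [Li+].[OH-]
Why: Mild saponification gives the free α-hydroxy acid without epimerisation.

**Step 8**
Reactants: 12 (2S)-3-[(3S)-3-(benzyloxy)-2,2-dimethyl-3,4-dihydro-2H-chromen-6-yl]-2-hydroxypropanoic acid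
Product: 13 (2S,5S)-5-{[(3S)-3-(benzyloxy)-2,2-dimethyl-3,4-dihydro-2H-chromen-6-yl]methyl}-2-tert-butyl-1,3-dioxolan-4-one
Conditions: t-BuCHO, TsOH·H2O (cat.), H2SO4 (cat.), pentane/CH2Cl2, reflux, Dean–Stark; crystallisation of the cis isomer
Reagents that add atoms: pivalaldehyde, CC(C)(C)C=O
Why: Acid-catalysed acetalisation (Seebach self-regeneration of stereocentres) favours the cis dioxolanone, whose new acetal centre (2S) stores the chirality of the lactate carbon; the minor trans isomer must be removed because it would give the opposite quaternary configuration.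

**Step 9**
Reactants: 13 (2S,5S)-5-{[(3S)-3-(benzyloxy)-2,2-dimethyl-3,4-dihydro-2H-chromen-6-yl]methyl}-2-tert-butyl-1,3-dioxolan-4-one; 14 4-(benzyloxy)benzaldehyde
Product: 16 (2S,5R)-5-{[4-(benzyloxy)phenyl](hydroxy)methyl}-5-{[(3S)-3-(benzyloxy)-2,2-dimethyl-3,4-dihydro-2H-chromen-6-yl]methyl}-2-tert-butyl-1,3-dioxolan-4-one (both carbinol epimers), via lithium enolate 15 (not isolated)
Conditions: LiN(iPr)2 (LDA), THF, −78 °C, 30 min; then 14, −78 °C; AcOH quench at −78 °C
Reagents that add atoms: none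
Why: Intermolecular aldol addition of the Seebach dioxolanone enolate to a non-enolisable aldehyde forms the C4–C5 bond of the future butenolide; the aldehyde adds anti to the tert-butyl group, so it replaces the former hydrogen with retention and sets the quaternary centre (5R).

**Step 10**
Reactants: 16 (2S,5R)-5-{[4-(benzyloxy)phenyl](hydroxy)methyl}-5-{[(3S)-3-(benzyloxy)-2,2-dimethyl-3,4-dihydro-2H-chromen-6-yl]methyl}-2-tert-butyl-1,3-dioxolan-4-one (both carbinol epimers)
Product: 17 (2S,5R)-5-[4-(benzyloxy)benzoyl]-5-{[(3S)-3-(benzyloxy)-2,2-dimethyl-3,4-dihydro-2H-chromen-6-yl]methyl}-2-tert-butyl-1,3-dioxolan-4-one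
Conditions: Dess–Martin periodinane, CH2Cl2, 0 °C → rt
Reagents that add atoms: none
Why: Dess–Martin oxidation of the secondary benzylic alcohol converges both carbinol epimers to one aryl ketone under near-neutral conditions that leave the acetal and benzyl ethers intact.

**Step 11**
Reactants: 17 (2S,5R)-5-[4-(benzyloxy)benzoyl]-5-{[(3S)-3-(benzyloxy)-2,2-dimethyl-3,4-dihydro-2H-chromen-6-yl]methyl}-2-tert-butyl-1,3-dioxolan-4-one
Product: 18 methyl (2R)-2-{[(3S)-3-(benzyloxy)-2,2-dimethyl-3,4-dihydro-2H-chromen-6-yl]methyl}-3-[4-(benzyloxy)phenyl]-2-hydroxy-3-oxopropanoate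
Conditions: HCl (1.25 M) in MeOH, 50 °C
Reagents that add atoms: methanol, CO
Why: Acid-catalysed methanolysis (acetal cleavage and transesterification) releases the tertiary alcohol and the methyl ester without alkoxide base, avoiding retro-Claisen cleavage; the quaternary centre has no α-hydrogen and cannot epimerise.

**Step 12**
Reactants: 18 methyl (2R)-2-{[(3S)-3-(benzyloxy)-2,2-dimethyl-3,4-dihydro-2H-chromen-6-yl]methyl}-3-[4-(benzyloxy)phenyl]-2-hydroxy-3-oxopropanoate; 19 (benzyloxy)acetyl chloride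
Product: 20 methyl (2R)-2-{[(benzyloxy)acetyl]oxy}-2-{[(3S)-3-(benzyloxy)-2,2-dimethyl-3,4-dihydro-2H-chromen-6-yl]methyl}-3-[4-(benzyloxy)phenyl]-3-oxopropanoate
Conditions: pyridine, DMAP (cat.), CH2Cl2, 0 °C → rt
Reagents that add atoms: none
Why: DMAP-catalysed O-acylation with a reactive alkoxyacetyl chloride esterifies the hindered tertiary alcohol and installs the C2/C3 unit of the lactone.

**Step 13**
Reactants: 20 methyl (2R)-2-{[(benzyloxy)acetyl]oxy}-2-{[(3S)-3-(benzyloxy)-2,2-dimethyl-3,4-dihydro-2H-chromen-6-yl]methyl}-3-[4-(benzyloxy)phenyl]-3-oxopropanoate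
Product: 22 methyl (2R)-4-(benzyloxy)-3-[4-(benzyloxy)phenyl]-2-{[(3S)-3-(benzyloxy)-2,2-dimethyl-3,4-dihydro-2H-chromen-6-yl]methyl}-5-oxo-2,5-dihydrofuran-2-carboxylate, via β-hydroxy lactone 21 (not isolated)
Conditions: DBU, 4 Å MS, MeCN, 60 °C
Reagents that add atoms: none
Why: Intramolecular aldol condensation (5-exo attack of the alkoxyacetate enolate on the more electrophilic aryl ketone, then E1cB dehydration to the conjugated butenolide) is a standard way to make 3-alkoxy-4-aryl-5,5-disubstituted furanones and does not touch the quaternary centre.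

**Step 14**
Reactants: 22 methyl (2R)-4-(benzyloxy)-3-[4-(benzyloxy)phenyl]-2-{[(3S)-3-(benzyloxy)-2,2-dimethyl-3,4-dihydro-2H-chromen-6-yl]methyl}-5-oxo-2,5-dihydrofuran-2-carboxylate
Product: 23 butyrolactone V, methyl (2R)-4-hydroxy-2-{[(3S)-3-hydroxy-2,2-dimethyl-3,4-dihydro-2H-chromen-6-yl]methyl}-3-(4-hydroxyphenyl)-5-oxo-2,5-dihydrofuran-2-carboxylate
Conditions: H2 (1 atm), Pd(OH)2/C, EtOAc/MeOH, rt
Reagents that add atoms: none
Why: Catalytic hydrogenolysis removes the aryl, enol and alkyl benzyl ethers in one operation, while the tetrasubstituted conjugated enol double bond, the lactone and the methyl ester are inert.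

**Compound list**
1 | 4-bromophenol | Oc1ccc(Br)cc1 | starting material
2 | 3-chloro-3-methylbut-1-yne | C#CC(C)(C)Cl | starting material
3 | 1-bromo-4-[(2-methylbut-3-yn-2-yl)oxy]benzene | C#CC(C)(C)Oc1ccc(Br)cc1 | intermediate
4 | 4-bromo-2-(3-methylbuta-1,2-dien-1-yl)phenol (allenylphenol) | CC(C)=C=Cc1cc(Br)ccc1O | intermediate (not isolated)
5 | 6-bromo-2,2-dimethyl-2H-chromene | CC1(C)C=Cc2cc(Br)ccc2O1 | intermediate
6 | (3S,4S)-6-bromo-3,4-epoxy-2,2-dimethylchromane | Brc1ccc2c(c1)[C@H]3[C@H](O3)C(C)(C)O2 | intermediate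
7 | (3S)-6-bromo-2,2-dimethyl-3,4-dihydro-2H-chromen-3-ol | Brc1ccc2c(c1)C[C@H](O)C(C)(C)O2 | intermediate
8 | (3S)-3-(benzyloxy)-6-bromo-2,2-dimethyl-3,4-dihydro-2H-chromene | Brc1ccc2c(c1)C[C@H](OCc3ccccc3)C(C)(C)O2 | intermediate
9 | methyl (2S)-oxirane-2-carboxylate | COC(=O)[C@@H]1CO1 | starting material
10 | [(3S)-3-(benzyloxy)-2,2-dimethyl-3,4-dihydro-2H-chromen-6-yl]magnesium bromide | Br[Mg]c1ccc2c(c1)C[C@H](OCc3ccccc3)C(C)(C)O2 | intermediate (not isolated)
11 | methyl (2S)-3-[(3S)-3-(benzyloxy)-2,2-dimethyl-3,4-dihydro-2H-chromen-6-yl]-2-hydroxypropanoate | COC(=O)[C@@H](O)Cc1ccc2c(c1)C[C@H](OCc3ccccc3)C(C)(C)O2 | intermediate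
12 | (2S)-3-[(3S)-3-(benzyloxy)-2,2-dimethyl-3,4-dihydro-2H-chromen-6-yl]-2-hydroxypropanoic acid | OC(=O)[C@@H](O)Cc1ccc2c(c1)C[C@H](OCc3ccccc3)C(C)(C)O2 | intermediate
13 | (2S,5S)-5-{[(3S)-3-(benzyloxy)-2,2-dimethyl-3,4-dihydro-2H-chromen-6-yl]methyl}-2-tert-butyl-1,3-dioxolan-4-one (cis) | O=C1O[C@@H](C(C)(C)C)O[C@H]1Cc2ccc3c(c2)C[C@H](OCc4ccccc4)C(C)(C)O3 | intermediate
14 | 4-(benzyloxy)benzaldehyde | O=Cc1ccc(OCc2ccccc2)cc1 | starting material
15 | lithium enolate of 13 (lithium (2S)-2-tert-butyl-5-(chromanylmethyl)-1,3-dioxol-4-olate) | [Li]OC1=C(Cc2ccc3c(c2)C[C@H](OCc4ccccc4)C(C)(C)O3)O[C@H](C(C)(C)C)O1 | intermediate (not isolated)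
16 | (2S,5R)-5-{[4-(benzyloxy)phenyl](hydroxy)methyl}-5-{[(3S)-3-(benzyloxy)-2,2-dimethyl-3,4-dihydro-2H-chromen-6-yl]methyl}-2-tert-butyl-1,3-dioxolan-4-one, both carbinol epimers | O=C1O[C@@H](C(C)(C)C)O[C@]1(Cc2ccc3c(c2)C[C@H](OCc4ccccc4)C(C)(C)O3)C(O)c5ccc(OCc6ccccc6)cc5 | intermediate
17 | (2S,5R)-5-[4-(benzyloxy)benzoyl]-5-{[(3S)-3-(benzyloxy)-2,2-dimethyl-3,4-dihydro-2H-chromen-6-yl]methyl}-2-tert-butyl-1,3-dioxolan-4-one | O=C1O[C@@H](C(C)(C)C)O[C@]1(Cc2ccc3c(c2)C[C@H](OCc4ccccc4)C(C)(C)O3)C(=O)c5ccc(OCc6ccccc6)cc5 | intermediate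
18 | methyl (2R)-2-{[(3S)-3-(benzyloxy)-2,2-dimethyl-3,4-dihydro-2H-chromen-6-yl]methyl}-3-[4-(benzyloxy)phenyl]-2-hydroxy-3-oxopropanoate | COC(=O)[C@@](O)(Cc1ccc2c(c1)C[C@H](OCc3ccccc3)C(C)(C)O2)C(=O)c1ccc(OCc2ccccc2)cc1 | intermediate
19 | (benzyloxy)acetyl chloride | ClC(=O)COCc1ccccc1 | starting material
20 | methyl (2R)-2-{[(benzyloxy)acetyl]oxy}-2-{[(3S)-3-(benzyloxy)-2,2-dimethyl-3,4-dihydro-2H-chromen-6-yl]methyl}-3-[4-(benzyloxy)phenyl]-3-oxopropanoate | COC(=O)[C@@](OC(=O)COCc1ccccc1)(Cc1ccc2c(c1)C[C@H](OCc3ccccc3)C(C)(C)O2)C(=O)c1ccc(OCc2ccccc2)cc1 | intermediate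
21 | methyl (2R)-4-(benzyloxy)-3-[4-(benzyloxy)phenyl]-2-{[(3S)-3-(benzyloxy)-2,2-dimethyl-3,4-dihydro-2H-chromen-6-yl]methyl}-3-hydroxy-5-oxooxolane-2-carboxylate, mixture at C3/C4 | COC(=O)[C@]1(Cc2ccc3c(c2)C[C@H](OCc4ccccc4)C(C)(C)O3)OC(=O)C(OCc5ccccc5)C1(O)c6ccc(OCc7ccccc7)cc6 | intermediate (not isolated)
22 | methyl (2R)-4-(benzyloxy)-3-[4-(benzyloxy)phenyl]-2-{[(3S)-3-(benzyloxy)-2,2-dimethyl-3,4-dihydro-2H-chromen-6-yl]methyl}-5-oxo-2,5-dihydrofuran-2-carboxylate | COC(=O)[C@]1(Cc2ccc3c(c2)C[C@H](OCc4ccccc4)C(C)(C)O3)OC(=O)C(OCc5ccccc5)=C1c6ccc(OCc7ccccc7)cc6 | intermediate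
23 | butyrolactone V, methyl (2R)-4-hydroxy-2-{[(3S)-3-hydroxy-2,2-dimethyl-3,4-dihydro-2H-chromen-6-yl]methyl}-3-(4-hydroxyphenyl)-5-oxo-2,5-dihydrofuran-2-carboxylate | COC(=O)[C@]1(Cc2ccc3c(c2)C[C@H](O)C(C)(C)O3)OC(=O)C(O)=C1c1ccc(O)cc1 | target

**Totals**
Total step count: 14. Longest linear sequence: 14 steps (1 → 23); 2, 9, 14 and 19 are purchased.

**Three steps most likely to fail, with fallbacks**

Step 13 (ring closure). The alkoxyacetate enolate could instead attack the neighbouring methyl ester (Dieckmann closure to a tetronic acid), or the aldol adduct 21 could resist dehydration. The fallback sets out from 18 and comes back at 22. Alcohol 18 is esterified with 2-(benzyloxy)-2-(diethoxyphosphoryl)acetic acid (DCC, DMAP, CH2Cl2) to give methyl (2R)-2-{[2-(benzyloxy)-2-(diethoxyphosphoryl)acetyl]oxy}-2-{[(3S)-3-(benzyloxy)-2,2-dimethyl-3,4-dihydro-2H-chromen-6-yl]methyl}-3-[4-(benzyloxy)phenyl]-3-oxopropanoate F4. An intramolecular Horner–Wadsworth–Emmons olefination of the ketone (LiCl, DBU, MeCN) then gives 22 irreversibly, and phosphonate carbanions do not undergo the Dieckmann pathway readily.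

Step 11 (dioxolanone methanolysis). The α-hydroxy-β-keto ester may undergo α-ketol (acyloin) rearrangement or retro-Claisen cleavage while the hindered acetal is being opened. The fallback sets out from 16 and comes back at 18. The dioxolanone is opened before the ketone exists: K2CO3 in MeOH at 0 °C converts 16 into methyl (2R)-2-{[(3S)-3-(benzyloxy)-2,2-dimethyl-3,4-dihydro-2H-chromen-6-yl]methyl}-3-[4-(benzyloxy)phenyl]-2,3-dihydroxypropanoate F3. MnO2 in CH2Cl2 then oxidises only the secondary benzylic alcohol, under neutral conditions, to give 18.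

Step 6 (glycidate opening). The Grignard reagent may add to the ester or give halohydrin by-products. The fallback sets out from 8 and comes back at 12. Bromide 8 is coupled (Negishi; Pd2(dba)3/SPhos as the zerovalent palladium catalyst, DMF, 50 °C) with the organozinc iodide made from methyl (2R)-2-[(tert-butoxycarbonyl)amino]-3-iodopropanoate and Zn, giving methyl (2S)-3-[(3S)-3-(benzyloxy)-2,2-dimethyl-3,4-dihydro-2H-chromen-6-yl]-2-[(tert-butoxycarbonyl)amino]propanoate F1. Aqueous HCl/dioxane at 80 °C removes the carbamate and the methyl ester to give (2S)-2-amino-3-[(3S)-3-(benzyloxy)-2,2-dimethyl-3,4-dihydro-2H-chromen-6-yl]propanoic acid F2. Diazotisation (NaNO2, aq H2SO4/dioxane, 0 °C) replaces the amino group by hydroxyl with retention (double inversion through the α-lactone), giving 12.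

**Further compounds**
F1 | step 6 | methyl (2S)-3-[(3S)-3-(benzyloxy)-2,2-dimethyl-3,4-dihydro-2H-chromen-6-yl]-2-[(tert-butoxycarbonyl)amino]propanoate | COC(=O)[C@H](Cc1ccc2c(c1)C[C@H](OCc3ccccc3)C(C)(C)O2)NC(=O)OC(C)(C)C
F2 | step 6 | (2S)-2-amino-3-[(3S)-3-(benzyloxy)-2,2-dimethyl-3,4-dihydro-2H-chromen-6-yl]propanoic acid | N[C@@H](Cc1ccc2c(c1)C[C@H](OCc3ccccc3)C(C)(C)O2)C(=O)O
F3 | step 11 | methyl (2R)-2-{[(3S)-3-(benzyloxy)-2,2-dimethyl-3,4-dihydro-2H-chromen-6-yl]methyl}-3-[4-(benzyloxy)phenyl]-2,3-dihydroxypropanoate, both carbinol epimers | COC(=O)[C@@](O)(Cc1ccc2c(c1)C[C@H](OCc3ccccc3)C(C)(C)O2)C(O)c1ccc(OCc2ccccc2)cc1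
F4 | step 13 | methyl (2R)-2-{[2-(benzyloxy)-2-(diethoxyphosphoryl)acetyl]oxy}-2-{[(3S)-3-(benzyloxy)-2,2-dimethyl-3,4-dihydro-2H-chromen-6-yl]methyl}-3-[4-(benzyloxy)phenyl]-3-oxopropanoate, mixture at the phosphonate carbon | COC(=O)[C@@](OC(=O)C(OCc1ccccc1)P(=O)(OCC)OCC)(Cc1ccc2c(c1)C[C@H](OCc3ccccc3)C(C)(C)O2)C(=O)c1ccc(OCc2ccccc2)cc1
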